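**Retrosynthetic overview**

1. The succinimide is made last: an Evans syn-aldol forms C12–C13 on a C12 aldehyde, and N-acyl transfer from the auxiliary to a side-chain amide closes the imide. The C6 ketone stays masked as a silyl dienol ether until the final step, and C12 comes from formylation of a C11 alkyllithium.
2. Key disconnection: both carbocycles are formed at once by an intramolecular Diels–Alder reaction. C5–C10 (the ring-fusion bond) closes ring A through the C4–C3–C2–C1 tether and C8–C9 completes ring B, starting from an acyclic 2-siloxy vinylallene / (E)-enoate.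
3. Enabling feature: in ring B the C6 ketone is 1,3 to the C8 exocyclic methylene, with the ring-fusion CH (C5) α to the ketone. The array C5–C6(=O)–C7–C8(=C17H2) is the retron of the diene C5=C6(OSi)–C7=C8=C17, and C9–C10 (C9 carrying a carbon that can be an ester) is the dienophile. The equatorial C2–Cl, lying between the axial methyls on C4 and C10, fixes the face.
4. The acyclic precursor comes from a vinylogous Mukaiyama aldol (C1–C2 bond, C2–O stereocentre), Appel inversion to C2–Cl, then hydroboration, propargylation and oxidation to the allenyl ketone.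
5. Ring order: rings A and B together (step 9), succinimide ring last (step 15).

Key step: step 9

Remark: labdane numbering is used for the carbon atoms (C1–C10 decalin, C17 exocyclic CH2, C11–C16 side chain and imide). The target SMILES corresponds to 2S,5S,9S,10R,12S,13R: a trans-decalin with equatorial 2α-Cl and a syn C12/C13 aldol relationship.
Assumption: the (S,S) ligand in step 3 is assumed to direct Si-face attack. The sense would be checked by MTPA ester analysis and the antipodal ligand used if it is opposite.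

**Step 1**
Reactants: 1 methyl 3,3-dimethylpent-4-enoate
Product: 2 3,3-dimethylpent-4-enal
Conditions: DIBAL-H (1.05 equiv), CH2Cl2, −78 °C; aq. potassium sodium tartrate
Reagents that add atoms: none
Why: Partial ester reduction stops at the aldehyde because the tetrahedral aluminium hemiacetal is stable at −78 °C until work-up.

**Step 2**
Reactants: 3 methyl 3-methylbut-2-enoate
Product: 5 tert-butyl[(1-methoxy-3-methylbuta-1,3-dien-1-yl)oxy]dimethylsilane, via lithium dienolate 4 (not isolated)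
Conditions: LDA, THF, −78 °C; then TBSCl, DMPU, −78 °C to rt
Reagents that add atoms: tert-butyldimethylsilyl chloride, CC(C)(C)[Si](C)(C)Cl
Why: γ-Deprotonation of the senecioate and O-silylation of the extended enolate give the silyl dienol ether needed for a vinylogous Mukaiyama aldol reaction.

**Step 3**
Reactants: 2 3,3-dimethylpent-4-enal; 5 tert-butyl[(1-methoxy-3-methylbuta-1,3-dien-1-yl)oxy]dimethylsilane
Product: 6 methyl (2E,5S)-5-hydroxy-3,7,7-trimethylnona-2,8-dienoate
Conditions: SiCl4 (1.1 equiv), (S,S)-[(C20H12)(NMe)2P(O)N(Me)]2(CH2)5 (binaphthyldiamine-derived bis-phosphoramide, 5 mol %), iPr2NEt (10 mol %), CH2Cl2, −78 °C; aq. NaHCO3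
Reagents that add atoms: none
Why: Vinylogous Mukaiyama aldol reaction under Lewis-base-activated SiCl4: the dienolate attacks through its γ-carbon to give the (E)-enoate, and catalyst-controlled Si-face attack on the aldehyde sets the (5S) carbinol (future C2).

**Step 4**
Reactants: 6 methyl (2E,5S)-5-hydroxy-3,7,7-trimethylnona-2,8-dienoate
Product: 7 methyl (2E,5R)-5-chloro-3,7,7-trimethylnona-2,8-dienoate
Conditions: PPh3, N-chlorosuccinimide, THF, 0 °C to rt
Reagents that add atoms: N-chlorosuccinimide, O=C1CCC(=O)N1Cl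
Why: Appel-type chlorination (alkoxyphosphonium, SN2 by chloride) converts the unhindered secondary alcohol to the chloride with inversion, giving the C2 configuration of the target; the electron-poor enoate alkene cannot participate.

**Step 5**
Reactants: 7 methyl (2E,5R)-5-chloro-3,7,7-trimethylnona-2,8-dienoate
Product: 9 methyl (2E,5S)-5-chloro-9-hydroxy-3,7,7-trimethylnon-2-enoate, via alkylborane 8 (not isolated)
Conditions: 9-BBN, THF, 0 °C to rt; then 30% H2O2, 3 M aq. NaOAc, 0 °C to rt
Reagents that add atoms: hydrogen peroxide, OO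
Why: Anti-Markovnikov hydroboration–oxidation; 9-BBN selects the monosubstituted vinyl group over the trisubstituted conjugated alkene and tolerates ester and chloride (the descriptor changes only through CIP priorities).

**Step 6**
Reactants: 9 methyl (2E,5S)-5-chloro-9-hydroxy-3,7,7-trimethylnon-2-enoate
Product: 10 methyl (2E,5S)-5-chloro-3,7,7-trimethyl-9-oxonon-2-enoate
Conditions: Dess–Martin periodinane, NaHCO3, CH2Cl2, 0 °C to rt
Reagents that add atoms: none
Why: Buffered Dess–Martin oxidation of a primary alcohol to the aldehyde without touching the chloride or the enoate.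

**Step 7**
Reactants: 10 methyl (2E,5S)-5-chloro-3,7,7-trimethyl-9-oxonon-2-enoate
Product: 11 methyl (2E,5S,9RS)-5-chloro-9-hydroxy-3,7,7-trimethyldodec-2-en-11-ynoate
Conditions: propargyl bromide, Zn dust, THF/sat. aq. NH4Cl, 0 °C
Reagents that add atoms: propargyl bromide, C#CCBr
Why: Barbier-type propargylation: allenylzinc bromide adds by an SE2' pathway to the aldehyde only, giving the homopropargylic alcohol; the new carbinol centre is removed in the next step.

**Step 8**
Reactants: 11 methyl (2E,5S,9RS)-5-chloro-9-hydroxy-3,7,7-trimethyldodec-2-en-11-ynoate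
Product: 13 methyl (2E,5S)-5-chloro-3,7,7-trimethyl-9-oxododeca-2,10,11-trienoate, via alkynyl ketone 12 (not isolated)
Conditions: Dess–Martin periodinane, NaHCO3, CH2Cl2, 0 °C; then Et3N (0.2 equiv), CH2Cl2, 0 °C
Reagents that add atoms: none
Why: Oxidation gives the β,γ-alkynyl ketone, whose doubly activated C7 methylene undergoes amine-catalysed propargyl–allenyl prototropy to the conjugated 1,2-allenyl ketone, which is used at once.

**Step 9**
Reactants: 13 methyl (2E,5S)-5-chloro-3,7,7-trimethyl-9-oxododeca-2,10,11-trienoate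
Product: 15 methyl (1S,4aS,7S,8aS)-7-chloro-5,5,8a-trimethyl-2-methylidene-4-[(triisopropylsilyl)oxy]-1,2,4a,5,6,7,8,8a-octahydronaphthalene-1-carboxylate, via siloxy vinylallene 14 (not isolated)
Conditions: TIPSOTf (1.3 equiv), Et3N (2 equiv), CH2Cl2, −78 to 0 °C; pentane, cold aq. NaHCO3 wash; then PhMe (0.01 M), BHT, 80 °C
Reagents that add atoms: triisopropylsilyl trifluoromethanesulfonate, CC(C)[Si](OS(=O)(=O)C(F)(F)F)(C(C)C)C(C)C
Why: Soft enolization at the only enolizable sp3 position (C5H2) gives the (Z)-2-siloxy vinylallene 14, whose s-cis diene C5=C6(OSi)–C7=C8 reacts with the tethered (E)-enoate C9=C10 in a normal-demand intramolecular Diels–Alder reaction; it is asynchronous with C5–C10 leading, because the enol-ether carbon C5 and the enoate β-carbon C10 carry the largest frontier coefficients. The closest known reaction types are intramolecular Diels–Alder reactions of vinylallenes and the intramolecular double Michael reaction of in situ generated 2-siloxydienes with enoates. Ring A closes through the four-carbon tether C4–C3–C2–C1 by the C5–C10 bond (six-membered, chair-like tether), and ring B is the cycloadduct ring completed by C8–C9, so the open chain becomes the decalin in one operation; the orthogonal allene π bond becomes the C8 exocyclic methylene and the C6 oxygen emerges as the dienol ether of the β,γ-unsaturated ketone. C9 and C10 follow from the (E)-enoate geometry (C10 methyl cis to the C9 ester), and C5 follows from the ester-endo transition state, which places the outside substituent C4 cis to the C10 methyl and hence H-5 trans to it (trans fusion). The absolute sense comes from C2: chlorine must be equatorial in the chair-like tether, because an axial C2 substituent would be 1,3-diaxial to both the axial C4 methyl and the C10 methyl. The step needs Z enol ether geometry (thermodynamic, the bulky C4 trans to C7), endo over exo closure, and no [1,5]-H shift of the vinylallene; the last is excluded because C4 is quaternary.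

**Step 10**
Reactants: 15 methyl (1S,4aS,7S,8aS)-7-chloro-5,5,8a-trimethyl-2-methylidene-4-[(triisopropylsilyl)oxy]-1,2,4a,5,6,7,8,8a-octahydronaphthalene-1-carboxylate
Product: 16 [(1S,4aS,7S,8aR)-7-chloro-5,5,8a-trimethyl-2-methylidene-4-[(triisopropylsilyl)oxy]-1,2,4a,5,6,7,8,8a-octahydronaphthalen-1-yl]methanol
Conditions: DIBAL-H (2.5 equiv), CH2Cl2, −78 °C; aq. potassium sodium tartrate
Reagents that add atoms: none
Why: Hydride reduction of the ester to the primary alcohol; the bulky silyl dienol ether and the secondary chloride are inert to DIBAL-H at −78 °C.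

**Step 11**
Reactants: 16 [(1S,4aS,7S,8aR)-7-chloro-5,5,8a-trimethyl-2-methylidene-4-[(triisopropylsilyl)oxy]-1,2,4a,5,6,7,8,8a-octahydronaphthalen-1-yl]methanol
Product: 17 (1S,4aS,7S,8aS)-7-chloro-1-(iodomethyl)-5,5,8a-trimethyl-2-methylidene-4-[(triisopropylsilyl)oxy]-1,2,4a,5,6,7,8,8a-octahydronaphthalene
Conditions: PPh3, I2, imidazole (premixed), CH2Cl2, 0 °C to rt
Reagents that add atoms: iodine, II
Why: Appel-type iodination of the primary alcohol through an alkoxyphosphonium iodide; premixing the reagents keeps free iodine away from the electron-rich siloxydiene.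

**Step 12**
Reactants: 17 (1S,4aS,7S,8aS)-7-chloro-1-(iodomethyl)-5,5,8a-trimethyl-2-methylidene-4-[(triisopropylsilyl)oxy]-1,2,4a,5,6,7,8,8a-octahydronaphthalene
Product: 19 2-[(1S,4aS,7S,8aR)-7-chloro-5,5,8a-trimethyl-2-methylidene-4-[(triisopropylsilyl)oxy]-1,2,4a,5,6,7,8,8a-octahydronaphthalen-1-yl]acetaldehyde, via alkyllithium 18 (not isolated)
Conditions: t-BuLi (2.1 equiv), Et2O/pentane, −78 °C; then DMF, −78 to 0 °C; H2O
Reagents that add atoms: N,N-dimethylformamide, CN(C)C=O
Why: Lithium–iodine exchange at the primary iodide is far faster than any reaction of the secondary chloride at −78 °C, and formylation of the alkyllithium with DMF delivers the one-carbon-homologated C12 aldehyde under non-acidic conditions.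

**Step 13**
Reactants: 20 (4R)-4-benzyl-1,3-oxazolidin-2-one; 21 3-cyanopropanoic acid
Product: 23 (4R)-4-benzyl-3-(3-cyanopropanoyl)-1,3-oxazolidin-2-one, via mixed pivalic anhydride 22 (not isolated)
Conditions: pivaloyl chloride, Et3N, THF, −20 °C; then 20, LiCl, −20 °C to rt
Reagents that add atoms: none
Why: N-Acylation of the oxazolidinone by the mixed anhydride at its less hindered carbonyl (LiCl/Et3N activation) gives the chiral imide carrying the latent C15 amide as a nitrile.

**Step 14**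
Reactants: 19 2-[(1S,4aS,7S,8aR)-7-chloro-5,5,8a-trimethyl-2-methylidene-4-[(triisopropylsilyl)oxy]-1,2,4a,5,6,7,8,8a-octahydronaphthalen-1-yl]acetaldehyde; 23 (4R)-4-benzyl-3-(3-cyanopropanoyl)-1,3-oxazolidin-2-one
Product: 25 (4R)-4-benzyl-3-{(2R,3S)-4-[(1S,4aS,7S,8aR)-7-chloro-5,5,8a-trimethyl-2-methylidene-4-[(triisopropylsilyl)oxy]-1,2,4a,5,6,7,8,8a-octahydronaphthalen-1-yl]-2-(cyanomethyl)-3-hydroxybutanoyl}-1,3-oxazolidin-2-one, via boron enolate 24 (not isolated)
Conditions: Bu2BOTf (1.1 equiv), iPr2NEt (1.3 equiv), CH2Cl2, 0 °C; then 19, −78 to 0 °C; pH 7 buffer, MeOH, 30% H2O2, 0 °C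
Reagents that add atoms: none
Why: Evans syn-aldol reaction: the (Z)-dibutylboron enolate reacts through a closed chair transition state on the face opposite the benzyl group, so the (R)-auxiliary sets 12S and 13R regardless of the remote decalin centres.

**Step 15**
Reactants: 25 (4R)-4-benzyl-3-{(2R,3S)-4-[(1S,4aS,7S,8aR)-7-chloro-5,5,8a-trimethyl-2-methylidene-4-[(triisopropylsilyl)oxy]-1,2,4a,5,6,7,8,8a-octahydronaphthalen-1-yl]-2-(cyanomethyl)-3-hydroxybutanoyl}-1,3-oxazolidin-2-one
Product: 27 (3R)-3-{(1S)-2-[(1S,4aS,7S,8aR)-7-chloro-5,5,8a-trimethyl-2-methylidene-4-[(triisopropylsilyl)oxy]-1,2,4a,5,6,7,8,8a-octahydronaphthalen-1-yl]-1-hydroxyethyl}pyrrolidine-2,5-dione, via primary amide 26 (not isolated)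
Conditions: [PtH(PMe2OH)(PMe2O)2H] (5 mol %), EtOH/H2O 4:1, 70 °C; evaporate; then DBU (1.5 equiv), THF, 0 °C to rt
Reagents that add atoms: water, O
Why: Neutral platinum-catalysed nitrile hydration gives the primary amide, whose nitrogen then attacks the activated exocyclic imide carbonyl (5-exo-trig N-acyl transfer) and expels the oxazolidinone to form the succinimide; the ketone is still masked, so the base cannot move the C8 double bond.

**Step 16**
Reactants: 27 (3R)-3-{(1S)-2-[(1S,4aS,7S,8aR)-7-chloro-5,5,8a-trimethyl-2-methylidene-4-[(triisopropylsilyl)oxy]-1,2,4a,5,6,7,8,8a-octahydronaphthalen-1-yl]-1-hydroxyethyl}pyrrolidine-2,5-dione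
Product: 28 haterumaimide G, (3R)-3-{(1S)-2-[(1S,4aS,7S,8aR)-7-chloro-5,5,8a-trimethyl-2-methylidene-4-oxodecahydronaphthalen-1-yl]-1-hydroxyethyl}pyrrolidine-2,5-dione
Conditions: TBAF (1.5 equiv), AcOH (2 equiv), THF, −20 to 0 °C; pH 7 buffer
Reagents that add atoms: none
Why: Fluoride cleaves the silyl dienol ether and the dienolate is protonated kinetically at the α-carbon C7 by acetic acid, which should give the β,γ-unsaturated C6 ketone with the C8 exocyclic methylene; buffered cold conditions are chosen to avoid conjugation and retro-aldol cleavage.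

**Compound list**

1 | methyl 3,3-dimethylpent-4-enoate | C=CC(C)(C)CC(=O)OC | starting material
2 | 3,3-dimethylpent-4-enal | C=CC(C)(C)CC=O | intermediate
3 | methyl 3-methylbut-2-enoate | CC(C)=CC(=O)OC | starting material
4 | lithium 1-methoxy-3-methylbuta-1,3-dien-1-olate | C=C(C)C=C(OC)O[Li] | intermediate (not isolated)
5 | tert-butyl[(1-methoxy-3-methylbuta-1,3-dien-1-yl)oxy]dimethylsilane | C=C(C)C=C(OC)O[Si](C)(C)C(C)(C)C | intermediate
6 | methyl (2E,5S)-5-hydroxy-3,7,7-trimethylnona-2,8-dienoate | C=CC(C)(C)C[C@@H](O)C/C(C)=C/C(=O)OC | intermediate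
7 | methyl (2E,5R)-5-chloro-3,7,7-trimethylnona-2,8-dienoate | C=CC(C)(C)C[C@H](Cl)C/C(C)=C/C(=O)OC | intermediate
8 | methyl (2E,5S)-9-(9-borabicyclo[3.3.1]nonan-9-yl)-5-chloro-3,7,7-trimethylnon-2-enoate | B1(CCC(C)(C)C[C@H](Cl)C/C(C)=C/C(=O)OC)C2CCCC1CCC2 | intermediate (not isolated)
9 | methyl (2E,5S)-5-chloro-9-hydroxy-3,7,7-trimethylnon-2-enoate | OCCC(C)(C)C[C@H](Cl)C/C(C)=C/C(=O)OC | intermediate
10 | methyl (2E,5S)-5-chloro-3,7,7-trimethyl-9-oxonon-2-enoate | O=CCC(C)(C)C[C@H](Cl)C/C(C)=C/C(=O)OC | intermediate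
11 | methyl (2E,5S,9RS)-5-chloro-9-hydroxy-3,7,7-trimethyldodec-2-en-11-ynoate | C#CCC(O)CC(C)(C)C[C@H](Cl)C/C(C)=C/C(=O)OC | intermediate
12 | methyl (2E,5S)-5-chloro-3,7,7-trimethyl-9-oxododec-2-en-11-ynoate | C#CCC(=O)CC(C)(C)C[C@H](Cl)C/C(C)=C/C(=O)OC | intermediate (not isolated)
13 | methyl (2E,5S)-5-chloro-3,7,7-trimethyl-9-oxododeca-2,10,11-trienoate | C=C=CC(=O)CC(C)(C)C[C@H](Cl)C/C(C)=C/C(=O)OC | intermediate
14 | methyl (2E,5R,8Z)-5-chloro-3,7,7-trimethyl-9-[(triisopropylsilyl)oxy]dodeca-2,8,10,11-tetraenoate | C=C=C/C(O[Si](C(C)C)(C(C)C)C(C)C)=C/C(C)(C)C[C@H](Cl)C/C(C)=C/C(=O)OC | intermediate (not isolated)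
15 | methyl (1S,4aS,7S,8aS)-7-chloro-5,5,8a-trimethyl-2-methylidene-4-[(triisopropylsilyl)oxy]-1,2,4a,5,6,7,8,8a-octahydronaphthalene-1-carboxylate (trans-fused, ester cis to the angular methyl, Cl equatorial) | C=C1C=C(O[Si](C(C)C)(C(C)C)C(C)C)[C@H]2C(C)(C)C[C@H](Cl)C[C@]2(C)[C@H]1C(=O)OC | intermediate
16 | [(1S,4aS,7S,8aR)-7-chloro-5,5,8a-trimethyl-2-methylidene-4-[(triisopropylsilyl)oxy]-1,2,4a,5,6,7,8,8a-octahydronaphthalen-1-yl]methanol | C=C1C=C(O[Si](C(C)C)(C(C)C)C(C)C)[C@H]2C(C)(C)C[C@H](Cl)C[C@]2(C)[C@H]1CO | intermediate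
17 | (1S,4aS,7S,8aS)-7-chloro-1-(iodomethyl)-5,5,8a-trimethyl-2-methylidene-4-[(triisopropylsilyl)oxy]-1,2,4a,5,6,7,8,8a-octahydronaphthalene | C=C1C=C(O[Si](C(C)C)(C(C)C)C(C)C)[C@H]2C(C)(C)C[C@H](Cl)C[C@]2(C)[C@H]1CI | intermediate
18 | {[(1S,4aS,7S,8aR)-7-chloro-5,5,8a-trimethyl-2-methylidene-4-[(triisopropylsilyl)oxy]-1,2,4a,5,6,7,8,8a-octahydronaphthalen-1-yl]methyl}lithium | C=C1C=C(O[Si](C(C)C)(C(C)C)C(C)C)[C@H]2C(C)(C)C[C@H](Cl)C[C@]2(C)[C@H]1C[Li] | intermediate (not isolated)
19 | 2-[(1S,4aS,7S,8aR)-7-chloro-5,5,8a-trimethyl-2-methylidene-4-[(triisopropylsilyl)oxy]-1,2,4a,5,6,7,8,8a-octahydronaphthalen-1-yl]acetaldehyde | C=C1C=C(O[Si](C(C)C)(C(C)C)C(C)C)[C@H]2C(C)(C)C[C@H](Cl)C[C@]2(C)[C@H]1CC=O | intermediate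
20 | (4R)-4-benzyl-1,3-oxazolidin-2-one | O=C1N[C@H](Cc2ccccc2)CO1 | starting material
21 | 3-cyanopropanoic acid | N#CCCC(=O)O | starting material
22 | 3-cyanopropanoic pivalic anhydride | N#CCCC(=O)OC(=O)C(C)(C)C | intermediate (not isolated)
23 | (4R)-4-benzyl-3-(3-cyanopropanoyl)-1,3-oxazolidin-2-one | N#CCCC(=O)N1[C@H](Cc2ccccc2)COC1=O | intermediate
24 | (Z)-dibutylboron enolate of 23 | N#CC/C=C(\OB(CCCC)CCCC)N1[C@H](Cc2ccccc2)COC1=O | intermediate (not isolated)
25 | (4R)-4-benzyl-3-{(2R,3S)-4-[(1S,4aS,7S,8aR)-7-chloro-5,5,8a-trimethyl-2-methylidene-4-[(triisopropylsilyl)oxy]-1,2,4a,5,6,7,8,8a-octahydronaphthalen-1-yl]-2-(cyanomethyl)-3-hydroxybutanoyl}-1,3-oxazolidin-2-one | C=C1C=C(O[Si](C(C)C)(C(C)C)C(C)C)[C@H]2C(C)(C)C[C@H](Cl)C[C@]2(C)[C@H]1C[C@H](O)[C@@H](CC#N)C(=O)N1[C@H](Cc2ccccc2)COC1=O | intermediate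
26 | (3R,4S)-3-{[(4R)-4-benzyl-2-oxo-1,3-oxazolidin-3-yl]carbonyl}-5-[(1S,4aS,7S,8aR)-7-chloro-5,5,8a-trimethyl-2-methylidene-4-[(triisopropylsilyl)oxy]-1,2,4a,5,6,7,8,8a-octahydronaphthalen-1-yl]-4-hydroxypentanamide | C=C1C=C(O[Si](C(C)C)(C(C)C)C(C)C)[C@H]2C(C)(C)C[C@H](Cl)C[C@]2(C)[C@H]1C[C@H](O)[C@@H](CC(N)=O)C(=O)N1[C@H](Cc2ccccc2)COC1=O | intermediate (not isolated)
27 | (3R)-3-{(1S)-2-[(1S,4aS,7S,8aR)-7-chloro-5,5,8a-trimethyl-2-methylidene-4-[(triisopropylsilyl)oxy]-1,2,4a,5,6,7,8,8a-octahydronaphthalen-1-yl]-1-hydroxyethyl}pyrrolidine-2,5-dione | C=C1C=C(O[Si](C(C)C)(C(C)C)C(C)C)[C@H]2C(C)(C)C[C@H](Cl)C[C@]2(C)[C@H]1C[C@H](O)[C@H]1CC(=O)NC1=O | intermediate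
28 | haterumaimide G, (3R)-3-{(1S)-2-[(1S,4aS,7S,8aR)-7-chloro-5,5,8a-trimethyl-2-methylidene-4-oxodecahydronaphthalen-1-yl]-1-hydroxyethyl}pyrrolidine-2,5-dione | C=C1CC(=O)[C@H]2C(C)(C)C[C@H](Cl)C[C@]2(C)[C@H]1C[C@H](O)[C@H]1CC(=O)NC1=O | target

**Step count**

Total steps: 16. Longest linear sequence: 14 steps (from 1 through steps 1, 3–12 and 14–16 to 28); steps 2 and 13 prepare the two side components.

**Steps most likely to fail**

Step 9. The silyl triflate/amine pair may add to or oligomerize the allenone instead of enolizing it at C5. The cycloaddition may also close through the exo transition state, which would give the cis-fused adduct, or be slowed by congestion at the C5–C10 bond. Fallback: leave the pericyclic manifold for an anionic Michael–Michael ring closure (intramolecular double Michael reaction). Setting out from 13, LiHMDS (THF, −78 °C) removes a C5 proton; the lithium enolate adds to the enoate at C10 through a chelated six-membered transition state (ring A), and the ester enolate so formed adds to the central allene carbon C8 (ring B). This gives the lithium dienolate of methyl (1S,4aS,7S,8aS)-7-chloro-5,5,8a-trimethyl-2-methylidene-4-oxodecahydronaphthalene-1-carboxylate F1, which is O-silylated in the same flask with TIPSOTf and so comes back to the route at 15.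

Step 16. Protonation of the dienolate may occur at C17 instead of C7, or fluoride/acetate may move the exocyclic double bond into conjugation with the C6 ketone once it is free; this happens at the very end with all other functionality present. Fallback: unmask the ketone before the side chain is built, where a conjugated isomer can be removed on a simple compound, and close the imide without base. Setting out from 19, TBAF/AcOH gives 2-[(1S,4aS,7S,8aR)-7-chloro-5,5,8a-trimethyl-2-methylidene-4-oxodecahydronaphthalen-1-yl]acetaldehyde F2. The boron aldol with enolate 24 then gives (4R)-4-benzyl-3-{(2R,3S)-4-[(1S,4aS,7S,8aR)-7-chloro-5,5,8a-trimethyl-2-methylidene-4-oxodecahydronaphthalen-1-yl]-2-(cyanomethyl)-3-hydroxybutanoyl}-1,3-oxazolidin-2-one F3. Platinum-catalysed hydration gives the corresponding primary amide, (3R,4S)-3-{[(4R)-4-benzyl-2-oxo-1,3-oxazolidin-3-yl]carbonyl}-5-[(1S,4aS,7S,8aR)-7-chloro-5,5,8a-trimethyl-2-methylidene-4-oxodecahydronaphthalen-1-yl]-4-hydroxypentanamide F4. This is cyclized thermally with 2-hydroxypyridine as a neutral bifunctional catalyst (PhMe, 80 °C) and comes back to the route at 28.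

Step 15. N-Acyl transfer from the oxazolidinone to the amide nitrogen may be slow, so that retro-aldol cleavage or opening of the oxazolidinone ring under base competes. Fallback: remove the auxiliary first and close the imide from an amic acid. Setting out from 25, LiOH/H2O2 (THF/H2O, 0 °C) gives (2R,3S)-4-[(1S,4aS,7S,8aR)-7-chloro-5,5,8a-trimethyl-2-methylidene-4-[(triisopropylsilyl)oxy]-1,2,4a,5,6,7,8,8a-octahydronaphthalen-1-yl]-2-(cyanomethyl)-3-hydroxybutanoic acid F5. Platinum-catalysed hydration of the nitrile gives (2R,3S)-2-(2-amino-2-oxoethyl)-4-[(1S,4aS,7S,8aR)-7-chloro-5,5,8a-trimethyl-2-methylidene-4-[(triisopropylsilyl)oxy]-1,2,4a,5,6,7,8,8a-octahydronaphthalen-1-yl]-3-hydroxybutanoic acid F6. Cyclodehydration with 1,1'-carbonyldiimidazole (THF, rt) comes back to the route at 27.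

**Further compounds**

F1 | step 9 | lithium dienolate of methyl (1S,4aS,7S,8aS)-7-chloro-5,5,8a-trimethyl-2-methylidene-4-oxodecahydronaphthalene-1-carboxylate | C=C1C=C(O[Li])[C@H]2C(C)(C)C[C@H](Cl)C[C@]2(C)[C@H]1C(=O)OC
F2 | step 16 | 2-[(1S,4aS,7S,8aR)-7-chloro-5,5,8a-trimethyl-2-methylidene-4-oxodecahydronaphthalen-1-yl]acetaldehyde | C=C1CC(=O)[C@H]2C(C)(C)C[C@H](Cl)C[C@]2(C)[C@H]1CC=O
F3 | step 16 | (4R)-4-benzyl-3-{(2R,3S)-4-[(1S,4aS,7S,8aR)-7-chloro-5,5,8a-trimethyl-2-methylidene-4-oxodecahydronaphthalen-1-yl]-2-(cyanomethyl)-3-hydroxybutanoyl}-1,3-oxazolidin-2-one | C=C1CC(=O)[C@H]2C(C)(C)C[C@H](Cl)C[C@]2(C)[C@H]1C[C@H](O)[C@@H](CC#N)C(=O)N1[C@H](Cc2ccccc2)COC1=O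
F4 | step 16 | (3R,4S)-3-{[(4R)-4-benzyl-2-oxo-1,3-oxazolidin-3-yl]carbonyl}-5-[(1S,4aS,7S,8aR)-7-chloro-5,5,8a-trimethyl-2-methylidene-4-oxodecahydronaphthalen-1-yl]-4-hydroxypentanamide | C=C1CC(=O)[C@H]2C(C)(C)C[C@H](Cl)C[C@]2(C)[C@H]1C[C@H](O)[C@@H](CC(N)=O)C(=O)N1[C@H](Cc2ccccc2)COC1=O
F5 | step 15 | (2R,3S)-4-[(1S,4aS,7S,8aR)-7-chloro-5,5,8a-trimethyl-2-methylidene-4-[(triisopropylsilyl)oxy]-1,2,4a,5,6,7,8,8a-octahydronaphthalen-1-yl]-2-(cyanomethyl)-3-hydroxybutanoic acid | C=C1C=C(O[Si](C(C)C)(C(C)C)C(C)C)[C@H]2C(C)(C)C[C@H](Cl)C[C@]2(C)[C@H]1C[C@H](O)[C@@H](CC#N)C(=O)O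
F6 | step 15 | (2R,3S)-2-(2-amino-2-oxoethyl)-4-[(1S,4aS,7S,8aR)-7-chloro-5,5,8a-trimethyl-2-methylidene-4-[(triisopropylsilyl)oxy]-1,2,4a,5,6,7,8,8a-octahydronaphthalen-1-yl]-3-hydroxybutanoic acid | C=C1C=C(O[Si](C(C)C)(C(C)C)C(C)C)[C@H]2C(C)(C)C[C@H](Cl)C[C@]2(C)[C@H]1C[C@H](O)[C@@H](CC(N)=O)C(=O)O
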